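**Retrosynthetic overview**
1. Esters last: the phenol is freed from its acetate, the angelate is put on the allylic ring-B alcohol by Yamaguchi esterification, and the aroyl ester on the ring-B alcohol obtained by hydroxyl-directed reduction of a ring-B ketone.
2. Ring B (seven-membered) is closed second, by ring-closing metathesis at its trisubstituted C=C, from a cyclopentane carrying a methallyl ketone arm and a silyloxyallyl arm trans to each other.
3. Ring A (cyclopentane) is made first, in the key step: formal [3+2] union of an open-chain (E)-β-methyl-γ-silyloxy enone with the ketone homoenolate CH2–CH2–C(=O)iPr (ring-opened 1-isopropylcyclopropanol), by conjugate addition then aldol closure.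
4. Enabling feature: in ring A the carbinol carbon (C–OH, iPr) is bonded to the ring-fusion CH, which is alpha to the oxygenated ring-B carbon bearing the aroyl ester, and the methyl-bearing quaternary fusion carbon is beta to that carbon. At the ketone level this is an aldol retron and a Michael retron on one enolate; a three-atom unit adds to one face of a ring alkene only (cis fusion), so the union is done on the open-chain E-enone and ring B is closed afterwards to give the trans fusion.
5. The enone comes from acrolein and ethynyltrimethylsilane: asymmetric alkynylation sets the one stereocentre that controls all others, carboalumination sets the E alkene.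

Key step: step 7

Assumption: the ProPhenol antipode used in step 1 is the one that delivers the 3S alcohol; 2-methylallylmagnesium chloride, 4-acetoxybenzoyl chloride and angelic acid are purchased.

**Step 1**
Reactants: 1 acrolein (prop-2-enal); 2 ethynyltrimethylsilane
Product: 4 (3S)-5-(trimethylsilyl)pent-1-en-4-yn-3-ol, via zinc alkynylide 3 (not isolated)
Conditions: Me2Zn (3 equiv), ProPhenol ligand (10 mol %, antipode giving the S alcohol), Ph3PO (20 mol %), PhMe, 0 °C
Reagents that add atoms: none
Why: Zn–ProPhenol asymmetric alkynylation of an enal, in which the ligand-bound zinc alkynylide adds 1,2 to one carbonyl face and so sets the S carbinol.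

**Step 2**
Reactants: 4 (3S)-5-(trimethylsilyl)pent-1-en-4-yn-3-ol
Product: 5 tert-butyldimethyl{[(3S)-5-(trimethylsilyl)pent-1-en-4-yn-3-yl]oxy}silane
Conditions: TBSCl, imidazole, DMF, rt
Reagents that add atoms: tert-butyldimethylsilyl chloride CC(C)(C)[Si](C)(C)Cl
Why: Standard imidazole-promoted silylation, which installs the bulky, non-chelating silyl ether that serves as stereocontrol element in step 7.

**Step 3**
Reactants: 5 tert-butyldimethyl{[(3S)-5-(trimethylsilyl)pent-1-en-4-yn-3-yl]oxy}silane
Product: 6 tert-butyldimethyl{[(3S)-pent-1-en-4-yn-3-yl]oxy}silane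
Conditions: K2CO3 (cat.), MeOH, rt
Reagents that add atoms: none
Why: Methoxide-mediated protodesilylation of the alkynylsilane, which cleaves the C–Si bond and leaves the secondary O–Si bond untouched.

**Step 4**
Reactants: 6 tert-butyldimethyl{[(3S)-pent-1-en-4-yn-3-yl]oxy}silane
Product: 8 methyl (2E,4S)-4-[(tert-butyldimethylsilyl)oxy]-3-methylhexa-2,5-dienoate, via alkenyldimethylalane 7 (not isolated)
Conditions: Me3Al (2.5 equiv), Cp2ZrCl2 (0.25 equiv), CH2Cl2, 0 °C → rt; then ClCO2Me, 0 °C → rt
Reagents that add atoms: trimethylaluminium C[Al](C)C; methyl chloroformate COC(Cl)=O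
Why: Negishi zirconium-catalysed carboalumination adds methyl and aluminium syn across the alkyne (methyl to the internal carbon) and the alkenylalane is acylated by the chloroformate with retention, which fixes the E trisubstituted alkene.

**Step 5**
Reactants: 8 methyl (2E,4S)-4-[(tert-butyldimethylsilyl)oxy]-3-methylhexa-2,5-dienoate
Product: 10 (5E,7S)-7-[(tert-butyldimethylsilyl)oxy]-2,6-dimethylnona-1,5,8-trien-4-one, via Weinreb amide 9 (not isolated)
Conditions: MeNH(OMe)·HCl, iPrMgCl, THF, −20 °C; then 2-methylallylmagnesium chloride, −78 °C → −20 °C; cold aq. NH4Cl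
Reagents that add atoms: 2-methylallylmagnesium chloride CC(=C)C[Mg]Cl
Why: One-pot Weinreb ketone synthesis, in which the magnesium amide turns the ester into the N-methoxy-N-methylamide and the chelated tetrahedral adduct of the allyl Grignard reagent survives until cold buffered work-up, so that addition stops at the β,γ-unsaturated ketone.

**Step 6**
Reactants: 11 methyl 2-methylpropanoate
Product: 12 1-(propan-2-yl)cyclopropan-1-ol
Conditions: EtMgBr (2.4 equiv), Ti(OiPr)4 (0.2 equiv), Et2O, 0 °C → rt; aq. H2SO4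
Reagents that add atoms: ethylmagnesium bromide CC[Mg]Br
Why: Kulinkovich cyclopropanation, in which the titanacyclopropane formed from two ethyl groups acts as a 1,2-dicarbanion toward the ester carbonyl.

**Step 7**
Reactants: 10 (5E,7S)-7-[(tert-butyldimethylsilyl)oxy]-2,6-dimethylnona-1,5,8-trien-4-one; 12 1-(propan-2-yl)cyclopropan-1-ol
Product: 15 1-[(1R,2R,5S)-5-[(1S)-1-[(tert-butyldimethylsilyl)oxy]prop-2-en-1-yl]-2-hydroxy-5-methyl-2-(propan-2-yl)cyclopentyl]-3-methylbut-3-en-1-one, via zinc homoenolate 13 (not isolated), via zinc enolate 14 (not isolated)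
Conditions: 12 (2.4 equiv), Et2Zn (1.2 equiv), THF, 0 °C → rt; then Cu(OTf)2 (10 mol %), P(OEt)3 (20 mol %), 10, −20 °C → rt; aq. NH4Cl
Reagents that add atoms: none
Why: Proposed new method: Et2Zn deprotonates two molecules of 12 and the strained zinc cyclopropoxides open to the ethyl-free zinc homoenolate 13; its alkyl group passes to monovalent copper (formed from Cu(OTf)2 in the flask) and adds 1,4 to the s-cis enone of 10, and the resulting (Z)-zinc enolate 14 attacks the ketone that the nucleophile itself carries in a zinc-chelated, Zimmerman–Traxler-like 5-(enolexo)-exo-trig aldol closure of the cyclopentane. The closest known reaction types are the conjugate addition of cyclopropanol-derived zinc homoenolates to enones (which stops at 1,6-diketones) and the copper-catalysed dialkylzinc conjugate addition–aldol cyclisation of keto-enones; new are the β,β-disubstituted acceptor and the capture of the enolate by the carbonyl of the reagent. The quaternary carbon is controlled by the neighbouring silyloxy stereocentre through a Felkin–Anh-type transition state (C–OSi bond anti to the incoming reagent, vinyl group beside the C=C, hydrogen beside the methyl). The ring CH is controlled by the quaternary carbon, the acyl group going trans to the large silyloxyallyl arm (also the thermodynamic outcome, since this centre can equilibrate through the enolate or by retro-aldol), and the carbinol carbon by the zinc chelate between enolate oxygen and ketone oxygen, which puts OH cis to the acyl group and isopropyl trans to it. The step needs 1,4- instead of 1,2-addition, transfer of the homoenolate group only, and ring closure faster than proton transfer from the doubly activated CH2 of the methallyl ketone; the soft copper–zinc reagent, the absence of ethyl groups and of any proton source, and the chelated five-ring closure should secure this.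

**Step 8**
Reactants: 15 1-[(1R,2R,5S)-5-[(1S)-1-[(tert-butyldimethylsilyl)oxy]prop-2-en-1-yl]-2-hydroxy-5-methyl-2-(propan-2-yl)cyclopentyl]-3-methylbut-3-en-1-one
Product: 16 (3R,3aR,8S,8aS)-8-[(tert-butyldimethylsilyl)oxy]-3-hydroxy-6,8a-dimethyl-3-(propan-2-yl)-2,3,3a,5,8,8a-hexahydroazulen-4(1H)-one
Conditions: second-generation Hoveyda–Grubbs catalyst (5 mol %), 1,4-benzoquinone (10 mol %), PhMe (2 mM), 80 °C
Reagents that add atoms: none
Why: Ring-closing metathesis of the vinyl and the 1,1-disubstituted alkene (ethene lost) closes the seven-membered ring B at its trisubstituted C=C, and because the two arms were placed trans on the cyclopentane in step 7 the ring fusion should be trans.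

**Step 9**
Reactants: 16 (3R,3aR,8S,8aS)-8-[(tert-butyldimethylsilyl)oxy]-3-hydroxy-6,8a-dimethyl-3-(propan-2-yl)-2,3,3a,5,8,8a-hexahydroazulen-4(1H)-one
Product: 17 (3R,3aS,4S,8S,8aS)-8-[(tert-butyldimethylsilyl)oxy]-6,8a-dimethyl-3-(propan-2-yl)-1,2,3,3a,4,5,8,8a-octahydroazulene-3,4-diol
Conditions: Me4NBH(OAc)3, MeCN–AcOH (1:1), −30 °C → −20 °C
Reagents that add atoms: none
Why: Evans–Saksena hydroxyl-directed reduction, in which the tertiary C-3 hydroxyl binds boron and delivers hydride to the carbonyl face on its own side (the face of the angular methyl), which should give the equatorial 4S alcohol with H-4 trans to H-3a.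

**Step 10**
Reactants: 17 (3R,3aS,4S,8S,8aS)-8-[(tert-butyldimethylsilyl)oxy]-6,8a-dimethyl-3-(propan-2-yl)-1,2,3,3a,4,5,8,8a-octahydroazulene-3,4-diol; 18 4-(acetyloxy)benzoyl chloride
Product: 19 (3R,3aS,4S,8S,8aS)-8-[(tert-butyldimethylsilyl)oxy]-3-hydroxy-6,8a-dimethyl-3-(propan-2-yl)-1,2,3,3a,4,5,8,8a-octahydroazulen-4-yl 4-(acetyloxy)benzoate
Conditions: Et3N, DMAP (cat.), CH2Cl2, 0 °C → rt
Reagents that add atoms: none
Why: DMAP-catalysed acylation of the only secondary hydroxyl, the tertiary carbinol being too hindered to react.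

**Step 11**
Reactants: 19 (3R,3aS,4S,8S,8aS)-8-[(tert-butyldimethylsilyl)oxy]-3-hydroxy-6,8a-dimethyl-3-(propan-2-yl)-1,2,3,3a,4,5,8,8a-octahydroazulen-4-yl 4-(acetyloxy)benzoate
Product: 20 (3R,3aS,4S,8S,8aS)-3,8-dihydroxy-6,8a-dimethyl-3-(propan-2-yl)-1,2,3,3a,4,5,8,8a-octahydroazulen-4-yl 4-(acetyloxy)benzoate
Conditions: HF·pyridine, pyridine, THF, 0 °C → rt
Reagents that add atoms: none
Why: Fluoride-driven Si–O cleavage under buffered acidic conditions, which should leave the aryl acetate and the benzoate ester intact.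

**Step 12**
Reactants: 20 (3R,3aS,4S,8S,8aS)-3,8-dihydroxy-6,8a-dimethyl-3-(propan-2-yl)-1,2,3,3a,4,5,8,8a-octahydroazulen-4-yl 4-(acetyloxy)benzoate; 21 angelic acid ((2Z)-2-methylbut-2-enoic acid)
Product: 23 (3R,3aS,4S,8S,8aS)-3-hydroxy-6,8a-dimethyl-8-{[(2Z)-2-methylbut-2-enoyl]oxy}-3-(propan-2-yl)-1,2,3,3a,4,5,8,8a-octahydroazulen-4-yl 4-(acetyloxy)benzoate, via mixed anhydride 22 (not isolated)
Conditions: 21, 2,4,6-trichlorobenzoyl chloride, Et3N, PhMe, rt; then 20, PhMe, 80 °C
Reagents that add atoms: none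
Why: Yamaguchi esterification through the mixed anhydride, heated without DMAP, a protocol that transfers the angeloyl group to hindered secondary alcohols without Z-to-E isomerisation to the tiglate.

**Step 13**
Reactants: 23 (3R,3aS,4S,8S,8aS)-3-hydroxy-6,8a-dimethyl-8-{[(2Z)-2-methylbut-2-enoyl]oxy}-3-(propan-2-yl)-1,2,3,3a,4,5,8,8a-octahydroazulen-4-yl 4-(acetyloxy)benzoate
Product: 24 (3R,3aS,4S,8S,8aS)-3-hydroxy-6,8a-dimethyl-8-{[(2Z)-2-methylbut-2-enoyl]oxy}-3-(propan-2-yl)-1,2,3,3a,4,5,8,8a-octahydroazulen-4-yl 4-hydroxybenzoate (target)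
Conditions: NH4OAc, MeOH–H2O (4:1), rt
Reagents that add atoms: none
Why: Chemoselective solvolysis of the aryl acetate, which is far more electrophilic than the alkyl benzoate and the hindered angelate, under neutral conditions that should not isomerise the angelate.

**Compound list**
1 | acrolein (prop-2-enal) | C=CC=O | starting material
2 | ethynyltrimethylsilane | C#C[Si](C)(C)C | starting material
3 | methyl[(trimethylsilyl)ethynyl]zinc | C[Zn]C#C[Si](C)(C)C | intermediate
4 | (3S)-5-(trimethylsilyl)pent-1-en-4-yn-3-ol | C=C[C@H](O)C#C[Si](C)(C)C | intermediate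
5 | tert-butyldimethyl{[(3S)-5-(trimethylsilyl)pent-1-en-4-yn-3-yl]oxy}silane | C=C[C@H](O[Si](C)(C)C(C)(C)C)C#C[Si](C)(C)C | intermediate
6 | tert-butyldimethyl{[(3S)-pent-1-en-4-yn-3-yl]oxy}silane | C=C[C@H](O[Si](C)(C)C(C)(C)C)C#C | intermediate
7 | [(1E,3S)-3-[(tert-butyldimethylsilyl)oxy]-2-methylpenta-1,4-dien-1-yl]dimethylalane | C=C[C@H](O[Si](C)(C)C(C)(C)C)/C(C)=C/[Al](C)C | intermediate
8 | methyl (2E,4S)-4-[(tert-butyldimethylsilyl)oxy]-3-methylhexa-2,5-dienoate | C=C[C@H](O[Si](C)(C)C(C)(C)C)/C(C)=C/C(=O)OC | intermediate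
9 | (2E,4S)-4-[(tert-butyldimethylsilyl)oxy]-N-methoxy-N,3-dimethylhexa-2,5-dienamide | C=C[C@H](O[Si](C)(C)C(C)(C)C)/C(C)=C/C(=O)N(C)OC | intermediate
10 | (5E,7S)-7-[(tert-butyldimethylsilyl)oxy]-2,6-dimethylnona-1,5,8-trien-4-one | C=C[C@H](O[Si](C)(C)C(C)(C)C)/C(C)=C/C(=O)CC(C)=C | intermediate
11 | methyl 2-methylpropanoate | COC(=O)C(C)C | starting material
12 | 1-(propan-2-yl)cyclopropan-1-ol | CC(C)C1(O)CC1 | intermediate
13 | bis(4-methyl-3-oxopentyl)zinc | CC(C)C(=O)CC[Zn]CCC(=O)C(C)C | intermediate
14 | (4-methyl-3-oxopentyl)zinc (4Z,6S)-6-[(1S)-1-[(tert-butyldimethylsilyl)oxy]prop-2-en-1-yl]-2,6,10-trimethyl-9-oxoundeca-1,4-dien-4-olate | C=C[C@H](O[Si](C)(C)C(C)(C)C)[C@@](C)(CCC(=O)C(C)C)/C=C(\O[Zn]CCC(=O)C(C)C)CC(C)=C | intermediate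
15 | 1-[(1R,2R,5S)-5-[(1S)-1-[(tert-butyldimethylsilyl)oxy]prop-2-en-1-yl]-2-hydroxy-5-methyl-2-(propan-2-yl)cyclopentyl]-3-methylbut-3-en-1-one | C=C[C@H](O[Si](C)(C)C(C)(C)C)[C@@]1(C)CC[C@@](O)(C(C)C)[C@@H]1C(=O)CC(C)=C | intermediate
16 | (3R,3aR,8S,8aS)-8-[(tert-butyldimethylsilyl)oxy]-3-hydroxy-6,8a-dimethyl-3-(propan-2-yl)-2,3,3a,5,8,8a-hexahydroazulen-4(1H)-one | CC(C)(C)[Si](C)(C)O[C@H]1C=C(C)CC(=O)[C@@H]2[C@]1(C)CC[C@@]2(O)C(C)C | intermediate
17 | (3R,3aS,4S,8S,8aS)-8-[(tert-butyldimethylsilyl)oxy]-6,8a-dimethyl-3-(propan-2-yl)-1,2,3,3a,4,5,8,8a-octahydroazulene-3,4-diol | CC(C)(C)[Si](C)(C)O[C@H]1C=C(C)C[C@H](O)[C@@H]2[C@]1(C)CC[C@@]2(O)C(C)C | intermediate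
18 | 4-(acetyloxy)benzoyl chloride | CC(=O)Oc1ccc(cc1)C(Cl)=O | starting material
19 | (3R,3aS,4S,8S,8aS)-8-[(tert-butyldimethylsilyl)oxy]-3-hydroxy-6,8a-dimethyl-3-(propan-2-yl)-1,2,3,3a,4,5,8,8a-octahydroazulen-4-yl 4-(acetyloxy)benzoate | CC(C)(C)[Si](C)(C)O[C@H]1C=C(C)C[C@H](OC(=O)c2ccc(OC(C)=O)cc2)[C@@H]2[C@]1(C)CC[C@@]2(O)C(C)C | intermediate
20 | (3R,3aS,4S,8S,8aS)-3,8-dihydroxy-6,8a-dimethyl-3-(propan-2-yl)-1,2,3,3a,4,5,8,8a-octahydroazulen-4-yl 4-(acetyloxy)benzoate | O[C@H]1C=C(C)C[C@H](OC(=O)c2ccc(OC(C)=O)cc2)[C@@H]2[C@]1(C)CC[C@@]2(O)C(C)C | intermediate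
21 | angelic acid, (2Z)-2-methylbut-2-enoic acid | C/C=C(/C)C(=O)O | starting material
22 | (2Z)-2-methylbut-2-enoic 2,4,6-trichlorobenzoic anhydride | C/C=C(/C)C(=O)OC(=O)c1c(Cl)cc(Cl)cc1Cl | intermediate
23 | (3R,3aS,4S,8S,8aS)-3-hydroxy-6,8a-dimethyl-8-{[(2Z)-2-methylbut-2-enoyl]oxy}-3-(propan-2-yl)-1,2,3,3a,4,5,8,8a-octahydroazulen-4-yl 4-(acetyloxy)benzoate | C/C=C(/C)C(=O)O[C@H]1C=C(C)C[C@H](OC(=O)c2ccc(OC(C)=O)cc2)[C@@H]2[C@]1(C)CC[C@@]2(O)C(C)C | intermediate
24 | (3R,3aS,4S,8S,8aS)-3-hydroxy-6,8a-dimethyl-8-{[(2Z)-2-methylbut-2-enoyl]oxy}-3-(propan-2-yl)-1,2,3,3a,4,5,8,8a-octahydroazulen-4-yl 4-hydroxybenzoate | C/C=C(/C)C(=O)O[C@H]1C=C(C)C[C@H](OC(=O)c2ccc(O)cc2)[C@@H]2[C@]1(C)CC[C@@]2(O)C(C)C | target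

**Step count**
Total: 13 steps. Longest linear sequence: 12 steps (steps 1–5 and 7–13, from acrolein); step 6 is a one-step side branch.

**Steps most likely to fail**

Step 7 (proposed new method). The conjugate addition may be slow at the fully substituted β-carbon of the open-chain enone. Proton transfer from the doubly activated CH2 may outrun the aldol closure and leave the open 1,6-diketone. Facial selectivity at the quaternary carbon may be poor. The fallback makes the two bonds in two known operations, setting out from 10 (with 13 generated from 12 as before). The enone and the zinc homoenolate are combined under the chlorotrimethylsilane-accelerated, copper-catalysed protocol established for zinc homoenolates and hindered enones (CuBr·SMe2, TMSCl, HMPA, THF). This should give the regiodefined silyl enol ether (4Z,6S)-6-[(1S)-1-[(tert-butyldimethylsilyl)oxy]prop-2-en-1-yl]-2,6,10-trimethyl-4-[(trimethylsilyl)oxy]undeca-1,4-dien-9-one F1. A separate intramolecular Mukaiyama aldol addition (TiCl4, CH2Cl2, −78 °C) then closes the cyclopentane and comes back to the route at 15.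

Step 8. Initiation and ring closure may be slow, because one alkene is a neopentyl-type silyloxyallyl group and the other is 1,1-disubstituted. Ruthenium hydride species may also move the β,γ-alkene into conjugation with the ketone. The fallback changes the metathesis substrate, setting out from 15. The silyl ether is removed first (HF·pyridine) to give 1-[(1R,2R,5S)-2-hydroxy-5-[(1S)-1-hydroxyprop-2-en-1-yl]-5-methyl-2-(propan-2-yl)cyclopentyl]-3-methylbut-3-en-1-one F2, whose free allylic hydroxyl is known to accelerate metathesis at the adjacent alkene. Ring closure with the same catalyst should then give (3R,3aR,8S,8aS)-3,8-dihydroxy-6,8a-dimethyl-3-(propan-2-yl)-2,3,3a,5,8,8a-hexahydroazulen-4(1H)-one F3. Selective silylation of the secondary hydroxyl (TBSOTf, 2,6-lutidine, CH2Cl2, −78 °C) comes back to the route at 16.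

Step 9. The hindered tertiary hydroxyl may fail to bind boron, so that conversion is low or hydride enters from the open face and the C-4 epimer forms. The fallback accepts that epimer and inverts it, setting out from 16. Undirected reduction with a small hydride (NaBH4, CeCl3·7H2O, MeOH, −78 °C) is expected to occur anti to the angular methyl and give (3R,3aS,4R,8S,8aS)-8-[(tert-butyldimethylsilyl)oxy]-6,8a-dimethyl-3-(propan-2-yl)-1,2,3,3a,4,5,8,8a-octahydroazulene-3,4-diol F4. Mitsunobu esterification with commercial 4-acetoxybenzoic acid (PPh3, DIAD, PhMe, 0 °C → rt) inverts the secondary carbinol and comes back to the route at 19.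

**Further compounds**
F1 | step 7 | (4Z,6S)-6-[(1S)-1-[(tert-butyldimethylsilyl)oxy]prop-2-en-1-yl]-2,6,10-trimethyl-4-[(trimethylsilyl)oxy]undeca-1,4-dien-9-one | C=C[C@H](O[Si](C)(C)C(C)(C)C)[C@@](C)(CCC(=O)C(C)C)/C=C(\O[Si](C)(C)C)CC(C)=C
F2 | step 8 | 1-[(1R,2R,5S)-2-hydroxy-5-[(1S)-1-hydroxyprop-2-en-1-yl]-5-methyl-2-(propan-2-yl)cyclopentyl]-3-methylbut-3-en-1-one | C=C[C@H](O)[C@@]1(C)CC[C@@](O)(C(C)C)[C@@H]1C(=O)CC(C)=C
F3 | step 8 | (3R,3aR,8S,8aS)-3,8-dihydroxy-6,8a-dimethyl-3-(propan-2-yl)-2,3,3a,5,8,8a-hexahydroazulen-4(1H)-one | O[C@H]1C=C(C)CC(=O)[C@@H]2[C@]1(C)CC[C@@]2(O)C(C)C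
F4 | step 9 | (3R,3aS,4R,8S,8aS)-8-[(tert-butyldimethylsilyl)oxy]-6,8a-dimethyl-3-(propan-2-yl)-1,2,3,3a,4,5,8,8a-octahydroazulene-3,4-diol | CC(C)(C)[Si](C)(C)O[C@H]1C=C(C)C[C@@H](O)[C@@H]2[C@]1(C)CC[C@@]2(O)C(C)C
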